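**Pl

an**
- Retrosynthesis: the three aryl silyl ethers are removed last. Ring C is cut at C4–C4a (aryl ketone bond) to an (S)-3-aryl-3-aryloxypropanoic acid. The C2–O1 ether bond is then cut to a B-ring cinnamyl carbonate and 3,5-bis(silyloxy)phenol. The B ring is cut at C8–prenyl and at its pyran ring, back to 5-bromo-2,4-dihydroxybenzaldehyde.
- Forward: the pyran ring of the chromene is annulated first, then the prenyl group is coupled on. The aldehyde is extended to a three-carbon chain, the A ring is attached through O1, and the chain end is oxidised. Ring C closes last.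
- Enabling feature: C4a lies ortho to O1 and next to the C5 oxygen. In the open precursor the A ring (C4a–C8a) is a 1-alkoxy-3,5-bis(silyloxy)benzene with a mirror plane through O1, so its two carbons ortho to O1 are identical and each has two ortho oxygens and one para oxygen. The O1–C2–C3 tether can bring C4 only to these carbons.
- Stereochemistry: C2 (S) is the only stereocentre. It is set by ligand control in an iridium-catalysed allylic etherification, and none of its bonds is touched afterwards.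

Key step: step 11

Remark: the (Sa,Sc,Sc) antipode of the binaphthol-derived phosphoramidite is assumed to deliver the (S)-ether, by analogy with simple cinnamyl carbonates, where O- and N-nucleophiles attack the same allyl face; if a test run shows the opposite sense, the mirror-image ligand is used.

**Route**

Step 1
Reactants: 1 5-bromo-2,4-dihydroxybenzaldehyde; 2 3-methylbut-2-enal
Product: 4 8-bromo-5-hydroxy-2,2-dimethyl-2H-chromene-6-carbaldehyde, via oxatriene 3 (not isolated)
Conditions: ethylenediammonium diacetate (20 mol%), xylene, reflux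
Reagents that add atoms: none
Why: Knoevenagel-type condensation at C3 of the resorcinol (the only free carbon between the two hydroxyls, C5 being brominated) and oxa-6π electrocyclisation through the non-chelated 4-OH should build the 2,2-dimethylpyran ring.

Step 2
Reactants: 4 8-bromo-5-hydroxy-2,2-dimethyl-2H-chromene-6-carbaldehyde; 5 tributyl(3-methylbut-2-enyl)stannane
Product: 6 5-hydroxy-2,2-dimethyl-8-(3-methylbut-2-enyl)-2H-chromene-6-carbaldehyde
Conditions: Pd(PPh3)4 (5 mol%), DMF, 100 °C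
Reagents that add atoms: none
Why: Stille coupling of the aryl bromide; reductive elimination from the aryl(η3-prenyl)palladium intermediate is expected at the unhindered CH2 terminus, giving the linear prenyl group, and the chelated phenol and the aldehyde are tolerated.

Step 3
Reactants: 6 5-hydroxy-2,2-dimethyl-8-(3-methylbut-2-enyl)-2H-chromene-6-carbaldehyde
Product: 7 5-(tert-butyldimethylsilyloxy)-2,2-dimethyl-8-(3-methylbut-2-enyl)-2H-chromene-6-carbaldehyde
Conditions: TBSCl, imidazole, DMAP (cat.), DMF, 40 °C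
Reagents that add atoms: tert-butyldimethylsilyl chloride, CC(C)(C)[Si](C)(C)Cl
Why: Standard silylation of a phenol; masking the chelated hydroxyl is needed for the later aryloxide and hydride chemistry and can be undone with fluoride at the end.

Step 4
Reactants: 7 5-(tert-butyldimethylsilyloxy)-2,2-dimethyl-8-(3-methylbut-2-enyl)-2H-chromene-6-carbaldehyde; 8 ethyl (triphenylphosphoranylidene)acetate
Product: 9 ethyl (E)-3-[5-(tert-butyldimethylsilyloxy)-2,2-dimethyl-8-(3-methylbut-2-enyl)-2H-chromen-6-yl]prop-2-enoate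
Conditions: toluene, 90 °C
Reagents that add atoms: none
Why: Wittig olefination with a stabilised ylide is base-free, so the aryl silyl ether survives, and it should give the E-enoate.

Step 5
Reactants: 9 ethyl (E)-3-[5-(tert-butyldimethylsilyloxy)-2,2-dimethyl-8-(3-methylbut-2-enyl)-2H-chromen-6-yl]prop-2-enoate
Product: 10 (E)-3-[5-(tert-butyldimethylsilyloxy)-2,2-dimethyl-8-(3-methylbut-2-enyl)-2H-chromen-6-yl]prop-2-en-1-ol
Conditions: DIBAL-H (2.5 equiv), CH2Cl2, −78 °C; aq. Rochelle salt
Reagents that add atoms: none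
Why: 1,2-Reduction of an α,β-unsaturated ester by DIBAL-H at low temperature gives the allylic alcohol without touching alkenes or the silyl ether.

Step 6
Reactants: 10 (E)-3-[5-(tert-butyldimethylsilyloxy)-2,2-dimethyl-8-(3-methylbut-2-enyl)-2H-chromen-6-yl]prop-2-en-1-ol
Product: 11 (E)-3-[5-(tert-butyldimethylsilyloxy)-2,2-dimethyl-8-(3-methylbut-2-enyl)-2H-chromen-6-yl]prop-2-enyl methyl carbonate
Conditions: ClCO2Me, pyridine, CH2Cl2, 0 °C
Reagents that add atoms: methyl chloroformate, COC(=O)Cl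
Why: Acylation of the primary allylic alcohol gives the linear carbonate, the standard leaving group for iridium-catalysed allylic substitution.

Step 7
Reactants: 12 phloroglucinol
Product: 13 3,5-bis(tert-butyldimethylsilyloxy)phenol
Conditions: TBSCl (2.0 equiv), imidazole, DMF, 0 °C → rt; chromatographic separation from mono- and tris-silyl ethers
Reagents that add atoms: tert-butyldimethylsilyl chloride, CC(C)(C)[Si](C)(C)Cl
Why: Partial silylation of a C3-symmetric triol can give only one bis-ether, which keeps one hydroxyl free as the future O1.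

Step 8
Reactants: 11 (E)-3-[5-(tert-butyldimethylsilyloxy)-2,2-dimethyl-8-(3-methylbut-2-enyl)-2H-chromen-6-yl]prop-2-enyl methyl carbonate; 13 3,5-bis(tert-butyldimethylsilyloxy)phenol
Product: 15 (S)-6-{1-[3,5-bis(tert-butyldimethylsilyloxy)phenoxy]prop-2-enyl}-5-(tert-butyldimethylsilyloxy)-2,2-dimethyl-8-(3-methylbut-2-enyl)-2H-chromene, via lithium aryloxide 14 (not isolated)
Conditions: 13 (2 equiv), n-BuLi, THF, −78 → 0 °C; then 11, [Ir(cod)Cl]2 (2 mol%), (Sa,Sc,Sc)-O,O'-(1,1'-binaphthyl-2,2'-diyl) N,N-bis[1-(2-methoxyphenyl)ethyl]phosphoramidite (4 mol%, pre-activated with n-PrNH2), THF, rt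
Reagents that add atoms: none
Why: Iridium-catalysed asymmetric allylic etherification; the cyclometalated iridium–phosphoramidite complex ionises the carbonate to an η3-allyl species and the aryloxide attacks the aryl-bearing terminus on the face fixed by the ligand, which sets C2 as S in the branched ether.

Step 9
Reactants: 15 (S)-6-{1-[3,5-bis(tert-butyldimethylsilyloxy)phenoxy]prop-2-enyl}-5-(tert-butyldimethylsilyloxy)-2,2-dimethyl-8-(3-methylbut-2-enyl)-2H-chromene
Product: 17 (S)-3-[3,5-bis(tert-butyldimethylsilyloxy)phenoxy]-3-[5-(tert-butyldimethylsilyloxy)-2,2-dimethyl-8-(3-methylbut-2-enyl)-2H-chromen-6-yl]propan-1-ol, via alkylborane 16 (not isolated)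
Conditions: 9-BBN (1.5 equiv), THF, 0 °C → rt; then NaBO3·4H2O, THF/H2O, rt
Reagents that add atoms: sodium perborate, [Na+].[O-]OB=O
Why: Hydroboration–oxidation; 9-BBN should add only to the monosubstituted vinyl group with boron at the terminal carbon, leaving the trisubstituted prenyl and the hindered chromene alkenes, and the mild perborate oxidation spares the aryl silyl ethers and the stereocentre.

Step 10
Reactants: 17 (S)-3-[3,5-bis(tert-butyldimethylsilyloxy)phenoxy]-3-[5-(tert-butyldimethylsilyloxy)-2,2-dimethyl-8-(3-methylbut-2-enyl)-2H-chromen-6-yl]propan-1-ol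
Product: 19 (S)-3-[3,5-bis(tert-butyldimethylsilyloxy)phenoxy]-3-[5-(tert-butyldimethylsilyloxy)-2,2-dimethyl-8-(3-methylbut-2-enyl)-2H-chromen-6-yl]propanoic acid, via aldehyde 18 (not isolated)
Conditions: TEMPO (0.2 equiv), PhI(OAc)2 (2.2 equiv), MeCN/pH 7 phosphate buffer, 0 °C → rt
Reagents that add atoms: water, O
Why: Oxoammonium-mediated oxidation of the primary alcohol through the aldehyde hydrate to the acid runs near neutral pH, which should avoid β-elimination of the aryloxide and leave the alkenes and silyl ethers alone.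

Step 11
Reactants: 19 (S)-3-[3,5-bis(tert-butyldimethylsilyloxy)phenoxy]-3-[5-(tert-butyldimethylsilyloxy)-2,2-dimethyl-8-(3-methylbut-2-enyl)-2H-chromen-6-yl]propanoic acid
Product: 21 (S)-5,7-bis(tert-butyldimethylsilyloxy)-2-[5-(tert-butyldimethylsilyloxy)-2,2-dimethyl-8-(3-methylbut-2-enyl)-2H-chromen-6-yl]chroman-4-one, via mixed anhydride 20 (not isolated)
Conditions: (CF3CO)2O (1.3 equiv), 2,6-di-tert-butyl-4-methylpyridine (3 equiv), CH2Cl2, −20 °C → rt
Reagents that add atoms: none
Why: The acid is converted into its acyl trifluoroacetate, whose acyl carbon is attacked by the A-ring carbon ortho to O1; loss of a proton to the hindered pyridine restores aromaticity and forms the C4–C4a bond. The closest known reaction is the intramolecular Friedel–Crafts acylation of 3-aryloxypropanoic acids to chroman-4-ones. Ring C closes as a six-membered ring by 6-exo-trig attack on the acyl carbon, with the C4a–C8a arene bond inside the new ring. No stereocentre is created, and C2 keeps its S configuration because none of its bonds takes part. The step needs attack on the A ring rather than on B-ring C6' (which would give an indanone) and needs the benzylic C2–O1 bond to stay intact. The first is secured by the three ortho/para oxygens and the symmetry of the A ring against a C6' that is meta to both B-ring oxygens, the second by the absence of free protic or Lewis acid.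

Step 12
Reactants: 21 (S)-5,7-bis(tert-butyldimethylsilyloxy)-2-[5-(tert-butyldimethylsilyloxy)-2,2-dimethyl-8-(3-methylbut-2-enyl)-2H-chromen-6-yl]chroman-4-one
Product: 22 (2S)-5,7-dihydroxy-2-[5-hydroxy-2,2-dimethyl-8-(3-methylbut-2-enyl)-2H-chromen-6-yl]chroman-4-one
Conditions: TBAF (3.5 equiv), AcOH (3.5 equiv), THF, 0 °C
Reagents that add atoms: none
Why: Fluoride cleaves the three aryl Si–O bonds, and the acetic acid buffer keeps the freed phenols protonated so that ring C should not open by retro-oxa-Michael reaction and C2 stays S.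

**Compound list**
1 | 5-bromo-2,4-dihydroxybenzaldehyde | O=Cc1cc(Br)c(O)cc1O | starting material
2 | 3-methylbut-2-enal | CC(C)=CC=O | starting material
3 | 5-bromo-2-hydroxy-3-(3-methylbut-2-enylidene)-4-oxocyclohexa-1,5-diene-1-carbaldehyde (oxatriene) | O=CC1=C(O)C(=CC=C(C)C)C(=O)C(Br)=C1 | intermediate
4 | 8-bromo-5-hydroxy-2,2-dimethyl-2H-chromene-6-carbaldehyde | O=Cc1cc(Br)c2OC(C)(C)C=Cc2c1O | intermediate
5 | tributyl(3-methylbut-2-enyl)stannane | CCCC[Sn](CCCC)(CCCC)CC=C(C)C | starting material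
6 | 5-hydroxy-2,2-dimethyl-8-(3-methylbut-2-enyl)-2H-chromene-6-carbaldehyde | CC(C)=CCc1cc(C=O)c(O)c2c1OC(C)(C)C=C2 | intermediate
7 | 5-(tert-butyldimethylsilyloxy)-2,2-dimethyl-8-(3-methylbut-2-enyl)-2H-chromene-6-carbaldehyde | CC(C)=CCc1cc(C=O)c(O[Si](C)(C)C(C)(C)C)c2c1OC(C)(C)C=C2 | intermediate
8 | ethyl (triphenylphosphoranylidene)acetate | CCOC(=O)C=P(c1ccccc1)(c1ccccc1)c1ccccc1 | starting material
9 | ethyl (E)-3-[5-(tert-butyldimethylsilyloxy)-2,2-dimethyl-8-(3-methylbut-2-enyl)-2H-chromen-6-yl]prop-2-enoate | CCOC(=O)/C=C/c1cc(CC=C(C)C)c2OC(C)(C)C=Cc2c1O[Si](C)(C)C(C)(C)C | intermediate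
10 | (E)-3-[5-(tert-butyldimethylsilyloxy)-2,2-dimethyl-8-(3-methylbut-2-enyl)-2H-chromen-6-yl]prop-2-en-1-ol | OC/C=C/c1cc(CC=C(C)C)c2OC(C)(C)C=Cc2c1O[Si](C)(C)C(C)(C)C | intermediate
11 | (E)-3-[5-(tert-butyldimethylsilyloxy)-2,2-dimethyl-8-(3-methylbut-2-enyl)-2H-chromen-6-yl]prop-2-enyl methyl carbonate | COC(=O)OC/C=C/c1cc(CC=C(C)C)c2OC(C)(C)C=Cc2c1O[Si](C)(C)C(C)(C)C | intermediate
12 | phloroglucinol | Oc1cc(O)cc(O)c1 | starting material
13 | 3,5-bis(tert-butyldimethylsilyloxy)phenol | Oc1cc(O[Si](C)(C)C(C)(C)C)cc(O[Si](C)(C)C(C)(C)C)c1 | intermediate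
14 | lithium 3,5-bis(tert-butyldimethylsilyloxy)phenoxide | [Li+].[O-]c1cc(O[Si](C)(C)C(C)(C)C)cc(O[Si](C)(C)C(C)(C)C)c1 | intermediate
15 | (S)-6-{1-[3,5-bis(tert-butyldimethylsilyloxy)phenoxy]prop-2-enyl}-5-(tert-butyldimethylsilyloxy)-2,2-dimethyl-8-(3-methylbut-2-enyl)-2H-chromene | CC(C)=CCc1cc([C@@H](Oc3cc(O[Si](C)(C)C(C)(C)C)cc(O[Si](C)(C)C(C)(C)C)c3)C=C)c(O[Si](C)(C)C(C)(C)C)c2c1OC(C)(C)C=C2 | intermediate
16 | 9-{(S)-3-[3,5-bis(tert-butyldimethylsilyloxy)phenoxy]-3-[5-(tert-butyldimethylsilyloxy)-2,2-dimethyl-8-(3-methylbut-2-enyl)-2H-chromen-6-yl]propyl}-9-borabicyclo[3.3.1]nonane | CC(C)=CCc1cc([C@@H](Oc3cc(O[Si](C)(C)C(C)(C)C)cc(O[Si](C)(C)C(C)(C)C)c3)CCB3C4CCCC3CCC4)c(O[Si](C)(C)C(C)(C)C)c2c1OC(C)(C)C=C2 | intermediate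
17 | (S)-3-[3,5-bis(tert-butyldimethylsilyloxy)phenoxy]-3-[5-(tert-butyldimethylsilyloxy)-2,2-dimethyl-8-(3-methylbut-2-enyl)-2H-chromen-6-yl]propan-1-ol | CC(C)=CCc1cc([C@@H](Oc3cc(O[Si](C)(C)C(C)(C)C)cc(O[Si](C)(C)C(C)(C)C)c3)CCO)c(O[Si](C)(C)C(C)(C)C)c2c1OC(C)(C)C=C2 | intermediate
18 | (S)-3-[3,5-bis(tert-butyldimethylsilyloxy)phenoxy]-3-[5-(tert-butyldimethylsilyloxy)-2,2-dimethyl-8-(3-methylbut-2-enyl)-2H-chromen-6-yl]propanal | CC(C)=CCc1cc([C@@H](Oc3cc(O[Si](C)(C)C(C)(C)C)cc(O[Si](C)(C)C(C)(C)C)c3)CC=O)c(O[Si](C)(C)C(C)(C)C)c2c1OC(C)(C)C=C2 | intermediate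
19 | (S)-3-[3,5-bis(tert-butyldimethylsilyloxy)phenoxy]-3-[5-(tert-butyldimethylsilyloxy)-2,2-dimethyl-8-(3-methylbut-2-enyl)-2H-chromen-6-yl]propanoic acid | CC(C)=CCc1cc([C@@H](Oc3cc(O[Si](C)(C)C(C)(C)C)cc(O[Si](C)(C)C(C)(C)C)c3)CC(=O)O)c(O[Si](C)(C)C(C)(C)C)c2c1OC(C)(C)C=C2 | intermediate
20 | (S)-3-[3,5-bis(tert-butyldimethylsilyloxy)phenoxy]-3-[5-(tert-butyldimethylsilyloxy)-2,2-dimethyl-8-(3-methylbut-2-enyl)-2H-chromen-6-yl]propanoic trifluoroacetic anhydride | CC(C)=CCc1cc([C@@H](Oc3cc(O[Si](C)(C)C(C)(C)C)cc(O[Si](C)(C)C(C)(C)C)c3)CC(=O)OC(=O)C(F)(F)F)c(O[Si](C)(C)C(C)(C)C)c2c1OC(C)(C)C=C2 | intermediate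
21 | (S)-5,7-bis(tert-butyldimethylsilyloxy)-2-[5-(tert-butyldimethylsilyloxy)-2,2-dimethyl-8-(3-methylbut-2-enyl)-2H-chromen-6-yl]chroman-4-one | CC(C)=CCc1cc([C@@H]2CC(=O)c3c(O[Si](C)(C)C(C)(C)C)cc(O[Si](C)(C)C(C)(C)C)cc3O2)c(O[Si](C)(C)C(C)(C)C)c2c1OC(C)(C)C=C2 | intermediate
22 | (2S)-5,7-dihydroxy-2-[5-hydroxy-2,2-dimethyl-8-(3-methylbut-2-enyl)-2H-chromen-6-yl]chroman-4-one | CC(C)=CCc1cc([C@@H]2CC(=O)c3c(O)cc(O)cc3O2)c(O)c2c1OC(C)(C)C=C2 | target

**Step count**
Total: 12 steps. Longest linear sequence: 11 steps (steps 1–6 and 8–12 from compound 1); step 7 is a one-step side branch.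

**Steps most likely to fail**

Step 8. Ionisation of the electron-rich, ortho-silyloxy cinnamyl carbonate at the crowded iridium centre may be slow. The branched ether may re-ionise on the metal and drift to the linear isomer with loss of enantiomeric purity, and the methoxide released may strip aryl silyl groups. Fallback: the C2–O1 bond is made by SN2 inversion instead of allylic substitution, setting out from enoate 9 and coming back at acid 19. Copper-catalysed asymmetric conjugate borylation of 9 (CuCl, NaOt-Bu cat., a Josiphos-type bisphosphine, B2pin2, MeOH, THF) should give the (R)-β-boryl ester F1. Oxidation with sodium perborate should give the (R)-β-hydroxy ester F2 with retention. Mitsunobu reaction of F2 with phenol 13 (PPh3, DIAD, toluene, 0 °C, kept cold and non-polar to suppress ionisation of the benzylic oxyphosphonium ion) should give the (S)-β-aryloxy ester F3 with inversion. Cleavage of the ethyl ester with Me3SnOH (1,2-dichloroethane, 70 °C) then leads to 19 without base-induced loss of the aryloxide or of the silyl groups.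

Step 11. Heterolysis of the doubly activated benzylic C2–O1 bond (loss of the aryloxide, racemisation) may outrun ring closure if any acid builds up, or the buffered acyl trifluoroacetate may be too weak an electrophile for the hindered ring carbon. Fallback: the polarity is reversed to an acid-free Parham cyclisation, setting out from phenol 13 and carbonate 11 and coming back at 21. Bromination of 13 (NBS, CH2Cl2, −78 °C) should give 2-bromo-3,5-bis(tert-butyldimethylsilyloxy)phenol F4. Used in place of 13 under the conditions of step 8, F4 gives the (S)-bromoaryl allyl ether F5. The conditions of steps 9 and 10 then give the (S)-bromo alcohol F6 and the (S)-bromo acid F7. Treatment of F7 with n-BuLi (2.1 equiv, THF, −100 °C) forms the lithium carboxylate, and bromine–lithium exchange lets the aryllithium add to the carboxylate to give 21 on work-up; the low temperature is chosen to outpace migration of the neighbouring silyl group from oxygen to carbon.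

Step 9. Hydroboration at the crowded vinyl group may be slow enough for the chromene double bond to begin to react, and the basic oxidative work-up may strip aryl silyl groups. Fallback: the terminal carbon is oxidised by palladium instead of boron, setting out from 15 and coming back at 19. A nitrite-modified, aldehyde-selective Wacker oxidation (PdCl2(PhCN)2, CuCl2, AgNO2, O2, t-BuOH/MeNO2, rt), directed to the terminal carbon by the allylic oxygen, should give aldehyde 18, which is isolated. Pinnick oxidation (NaClO2, NaH2PO4, 2-methylbut-2-ene, t-BuOH/H2O) then gives 19; no compound outside the list is made (F0).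

**Further compounds**
F1 | step 8 | ethyl (R)-3-[5-(tert-butyldimethylsilyloxy)-2,2-dimethyl-8-(3-methylbut-2-enyl)-2H-chromen-6-yl]-3-(4,4,5,5-tetramethyl-1,3,2-dioxaborolan-2-yl)propanoate | CC(C)=CCc1cc([C@H](B3OC(C)(C)C(C)(C)O3)CC(=O)OCC)c(O[Si](C)(C)C(C)(C)C)c2c1OC(C)(C)C=C2
F2 | step 8 | ethyl (R)-3-[5-(tert-butyldimethylsilyloxy)-2,2-dimethyl-8-(3-methylbut-2-enyl)-2H-chromen-6-yl]-3-hydroxypropanoate | CC(C)=CCc1cc([C@H](O)CC(=O)OCC)c(O[Si](C)(C)C(C)(C)C)c2c1OC(C)(C)C=C2
F3 | step 8 | ethyl (S)-3-[3,5-bis(tert-butyldimethylsilyloxy)phenoxy]-3-[5-(tert-butyldimethylsilyloxy)-2,2-dimethyl-8-(3-methylbut-2-enyl)-2H-chromen-6-yl]propanoate | CC(C)=CCc1cc([C@@H](Oc3cc(O[Si](C)(C)C(C)(C)C)cc(O[Si](C)(C)C(C)(C)C)c3)CC(=O)OCC)c(O[Si](C)(C)C(C)(C)C)c2c1OC(C)(C)C=C2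
F4 | step 11 | 2-bromo-3,5-bis(tert-butyldimethylsilyloxy)phenol | Oc1c(Br)c(O[Si](C)(C)C(C)(C)C)cc(O[Si](C)(C)C(C)(C)C)c1
F5 | step 11 | (S)-6-{1-[2-bromo-3,5-bis(tert-butyldimethylsilyloxy)phenoxy]prop-2-enyl}-5-(tert-butyldimethylsilyloxy)-2,2-dimethyl-8-(3-methylbut-2-enyl)-2H-chromene | CC(C)=CCc1cc([C@@H](Oc3cc(O[Si](C)(C)C(C)(C)C)cc(O[Si](C)(C)C(C)(C)C)c3Br)C=C)c(O[Si](C)(C)C(C)(C)C)c2c1OC(C)(C)C=C2
F6 | step 11 | (S)-3-[2-bromo-3,5-bis(tert-butyldimethylsilyloxy)phenoxy]-3-[5-(tert-butyldimethylsilyloxy)-2,2-dimethyl-8-(3-methylbut-2-enyl)-2H-chromen-6-yl]propan-1-ol | CC(C)=CCc1cc([C@@H](Oc3cc(O[Si](C)(C)C(C)(C)C)cc(O[Si](C)(C)C(C)(C)C)c3Br)CCO)c(O[Si](C)(C)C(C)(C)C)c2c1OC(C)(C)C=C2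
F7 | step 11 | (S)-3-[2-bromo-3,5-bis(tert-butyldimethylsilyloxy)phenoxy]-3-[5-(tert-butyldimethylsilyloxy)-2,2-dimethyl-8-(3-methylbut-2-enyl)-2H-chromen-6-yl]propanoic acid | CC(C)=CCc1cc([C@@H](Oc3cc(O[Si](C)(C)C(C)(C)C)cc(O[Si](C)(C)C(C)(C)C)c3Br)CC(=O)O)c(O[Si](C)(C)C(C)(C)C)c2c1OC(C)(C)C=C2
F0 | step 9 | none | none
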